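The data are simulated from invented constants; the scatter is artificial.

The pitfall in the grey run is to carry the red run's balance over as if the coupling partner stayed at what remains of its charge, with nothing else happening.

| setting | red | ochre | violet | grey |
|---|---|---|---|---|
| starting material | 1.00 M | 2.00 M | 1.00 M | 1.00 M |
| coupling partner | 0.800 M | 0.800 M | 1.60 M | 3.70 M |
| time |  |  |  | 56 min |

| red run: time / min | red run: [target] / M | ochre run: time / min | ochre run: [target] / M | violet run: time / min | violet run: [target] / M |
|---|---|---|---|---|---|
| 2.2 | 0.072 | 2.2 | 0.132 | 2.2 | 0.130 |
| 4.3 | 0.128 | 4.3 | 0.229 | 4.3 | 0.221 |
| 8.1 | 0.199 | 8.1 | 0.349 | 8.1 | 0.336 |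
| 15 | 0.288 | 15 | 0.476 | 15 | 0.440 |
| 29 | 0.378 | 29 | 0.573 | 29 | 0.538 |
| 56 | 0.432 | 56 | 0.599 | 56 | 0.576 |

(standard deviation of a reading: 0.003 M)

- apparent order in [starting material] of the starting rate, round the charge of the red run (the rate where two percent of its starting material have turned into target) (one fixed amount of target, the same in the runs compared)
- apparent order in [coupling partner] of the starting rate, round the charge of the red run (the rate where two percent of its starting material have turned into target)
- target in the grey run at 56 min, as a share of the starting material charged

- Overall: starting material + coupling partner -> target.
- Constant volume, constant temperature.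
- "The second partner" is coupling partner.
- An order is taken over about fifteen percent of the charge, up and down.

From the first red reading, the mean rate over that interval divided by the mean product of starting material and coupling partner, [S][R], gives 0.0444 M⁻¹ min⁻¹. This forward constant k_f is what I carry. The same sum gives 0.0423 M⁻¹ min⁻¹ for the ochre run and 0.0412 M⁻¹ min⁻¹ for the violet run, against a scatter of 4.17% on the first red reading, so I take both orders as one.

Now the books of the grey run, where starting material is the limiting reagent, 1.00 M against 3.70 M of partner. First entry, forward: I freeze the partner at the charge less the starting material, F = 2.70 M, which makes the step pseudo-first-order with a clock τ = 1/(k_f F) = 8.33 min. The 56 min asked are 6.72 clocks, longer than one clock. Second entry, return: the last red reading gives a quotient target/([S][R]) of 2.07 M⁻¹, with [S] and [R] taken as charge less target. This is a working figure, not an equilibrium constant: the red run still gains 0.0540 M over its last 27.0 min. Applied at F, it gives me a working target share of 84.8%. Third entry, loss: the same working sum for the violet run, with its partner charge less target, 1.02 M, gives 67.9%, while its last reading is 57.6% of the charge. I assume this fade grows as a power of that partner figure, which gives me a working factor of 0.648. My estimate closes the books at 54.9% as target, 15.2% as starting material and 29.9% gone elsewhere.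

The forecast gives 0.98, 0.93 and 60%, holding that “excess coupling partner opens something extra”. Its grey share stands above mine.

The grey run gives 60.1%, and the orders are 1.0 and 1.0.

    starting material + coupling partner ⇌ target (0.04536 M⁻¹ min⁻¹, 0.003246 min⁻¹)
    target + coupling partner → side product (0.009240 M⁻¹ min⁻¹)
    2 coupling partner → lost reagent (0.01338 M⁻¹ min⁻¹)

The fit with a decaying target forecast 83.2% for the grey run, with a residual of 7.9 scatter units. For the grey run, 6.72 frozen clocks reckon 0.121% as starting material on the forward step, against 39.9% of the charge that is not target. For the violet run, k_f times [S][R], where target equals two percent of the red charge, gives 0.0688 M min⁻¹, and the rate found there is 0.069 M min⁻¹.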